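**Retrosynthetic overview**
1. The ten-membered carbocycle is opened last, at C1=C10: ring-closing metathesis of a seco-diene, which should give the Z alkene the target needs.
2. The C9–O bond and the isopropenyl metathesis handle come from a hydroxyl-directed singlet-oxygen ene reaction of a prenyl group; the two esters follow by sequential acylation.
3. The C7–C8 bond comes from Barbier allylation of 3-methylbut-2-enal with a 3-(bromomethyl)butenolide, which relays C6 to C7 and C8.
4. Key disconnection: the lactone C6–O bond, made by a catalytic enantioselective 1,4-bromolactonisation of a 2-dienylacrylic acid; this sets C6 and delivers the lactone ring and the allylic bromide together.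
5. The acid comes from 5-hexen-2-one (olefination, reduction, boron–Wittig/Suzuki). Ring order: lactone ring first (step 4), ten-membered ring last (step 9).

Assumption: the SMILES is read as the 6,7-trans-fused germacranolide (6R,7S,8R,9R; 1(10)Z,4E; ester = angelate, (2Z)-2-methylbut-2-enoate); germacrane atom numbers are used in the text, and the CIP letters at C7 and C8 change along the route only through priority changes, never through inversion.

**Route**

Step 1
Reactants: 1 5-hexen-2-one; 2 diethyl {2-[methoxy(methyl)amino]-2-oxoethyl}phosphonate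
Product: 3 (2E)-N-methoxy-N,3-dimethylhepta-2,6-dienamide
Conditions: NaH, THF, 0 °C → 65 °C; minor Z isomer removed on silica
Reagents that add atoms: none
Why: Horner–Wadsworth–Emmons olefination of the methyl ketone with the stabilised Weinreb phosphonate gives mainly the E trisubstituted alkene (typically 4–6:1), and the minor isomer is separable.

Step 2
Reactants: 3 (2E)-N-methoxy-N,3-dimethylhepta-2,6-dienamide
Product: 4 (2E)-3-methylhepta-2,6-dienal
Conditions: i-Bu2AlH (1.2 equiv), THF, −78 °C; aq. potassium sodium tartrate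
Reagents that add atoms: none
Why: Weinreb amide reduction stops at the aldehyde because the chelated aluminium hemiaminal survives until the quench, and neither alkene nor the E geometry is touched.

Step 3
Reactants: 4 (2E)-3-methylhepta-2,6-dienal; 5 2,2'-methylenebis(4,4,5,5-tetramethyl-1,3,2-dioxaborolane); 6 2-bromoacrylic acid
Product: 9 (3E,5E)-6-methyl-2-methylidenedeca-3,5,9-trienoic acid, via lithiated bis(pinacolboryl)methane 7 (not isolated), via dienyl pinacol boronate 8 (not isolated)
Conditions: 5, lithium 2,2,6,6-tetramethylpiperidide, THF, 0 °C; 4, −78 °C → rt; then 6, Pd(dppf)Cl2 (3 mol%), aq. K2CO3, 45 °C; acidify to pH 3, BHT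
Reagents that add atoms: none
Why: Boron–Wittig olefination of the enal gives the (E)-dienyl boronate by syn B–O elimination, and Suzuki–Miyaura coupling with the 2-bromoacrylate salt in the same flask forms C7–C11 with retention of both alkene geometries; the acid is purified by base/acid extraction and used promptly.

Step 4
Reactants: 9 (3E,5E)-6-methyl-2-methylidenedeca-3,5,9-trienoic acid
Product: 10 (5R)-3-(bromomethyl)-5-[(1E)-2-methylhexa-1,5-dien-1-yl]furan-2(5H)-one
Conditions: N-bromosuccinimide (1.05 equiv), the 3,5-bis(trifluoromethyl)phenylurea of either 9-amino(9-deoxy)epi-quinine or 9-amino(9-deoxy)epi-quinidine (10 mol%, whichever leads to (5R)-10), PhMe/CHCl3 2:1, −50 °C, dark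
Reagents that add atoms: N-bromosuccinimide, O=C1CCC(=O)N1Br
Why: Proposed new method: catalytic enantioselective 1,4-(vinylogous) bromolactonisation of a 2-(1,3-dienyl)acrylic acid, in which the quinuclidine of the bifunctional catalyst ion-pairs the carboxylate while its urea N–H bonds hold N-bromosuccinimide over the unhindered C13 terminus of the s-trans diene (the conformer that places the carboxylate beside C6), bromine transfer to C13 shifts the charge to C6 where the C4=C5 alkene stabilises it as an allyl cation, and the bound carboxylate closes the five-membered ring on one face of C6 (closure on C4 would need a seven-membered ring), so that the C6–O bond, the butenolide and the allylic bromide form at once and C6 is set as R by catalyst control (the pseudo-enantiomer that calibration shows to deliver this sense is used), nucleophile-assisted delivery keeping the reagent off the other alkenes at −50 °C; the closest known reactions are amine–urea-catalysed asymmetric 1,4-bromolactonisations of conjugated enynes and 5-endo bromolactonisations of β,γ-unsaturated acids.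

Step 5
Reactants: 10 (5R)-3-(bromomethyl)-5-[(1E)-2-methylhexa-1,5-dien-1-yl]furan-2(5H)-one; 11 3-methylbut-2-enal
Product: 13 (4R,5R)-4-[(1S)-1-hydroxy-3-methylbut-2-en-1-yl]-3-methylidene-5-[(1E)-2-methylhexa-1,5-dien-1-yl]oxolan-2-one, via allylzinc bromide 12 (not isolated)
Conditions: Zn (activated dust), THF/sat. aq. NH4Cl, 0 °C → rt
Reagents that add atoms: none
Why: Barbier-type SE2′ allylation in which the ring-locked allylzinc behaves as an E-crotyl reagent and adds to the enal carbonyl through a closed six-membered chair transition state on the face of C7 opposite the C6 dienyl group, which sets C7 trans to C6 and C8 anti in the crotylation sense (1S in 13, the C8 configuration of the target), as known for 5-substituted 3-(bromomethyl)butenolides.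

Step 6
Reactants: 13 (4R,5R)-4-[(1S)-1-hydroxy-3-methylbut-2-en-1-yl]-3-methylidene-5-[(1E)-2-methylhexa-1,5-dien-1-yl]oxolan-2-one
Product: 15 (4R,5R)-4-[(1R,2R)-1,2-dihydroxy-3-methylbut-3-en-1-yl]-3-methylidene-5-[(1E)-2-methylhexa-1,5-dien-1-yl]oxolan-2-one, via threo allylic hydroperoxide 14 (not isolated)
Conditions: O2 (1 atm), tetraphenylporphyrin (0.5 mol%), white LED, CH2Cl2, −20 °C, to about 90% conversion; then PPh3 (1.1 equiv), 0 °C
Reagents that add atoms: dioxygen, O=O
Why: Schenck ene reaction in which the free C8 hydroxyl, held in the 1,3-allylic-strain conformer, hydrogen-bonds the incoming singlet oxygen so that the C9–O bond forms on the hydroxyl face (threo, 9R) with hydrogen abstraction from a C10 methyl, creating the isopropenyl group needed for ring closure, while the C4=C5 alkene is deactivated by its allylic lactone oxygen and the vinyl and methylidene-lactone alkenes are inert; PPh3 then reduces the hydroperoxide without touching a stereocentre.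

Step 7
Reactants: 15 (4R,5R)-4-[(1R,2R)-1,2-dihydroxy-3-methylbut-3-en-1-yl]-3-methylidene-5-[(1E)-2-methylhexa-1,5-dien-1-yl]oxolan-2-one; 16 (2Z)-2-methylbut-2-enoic acid (angelic acid)
Product: 18 (1R,2R)-1-hydroxy-3-methyl-1-[(2R,3R)-4-methylidene-2-[(1E)-2-methylhexa-1,5-dien-1-yl]-5-oxooxolan-3-yl]but-3-en-2-yl (2Z)-2-methylbut-2-enoate, via angelic 2,4,6-trichlorobenzoic mixed anhydride 17 (not isolated)
Conditions: 16, 2,4,6-trichlorobenzoyl chloride, Et3N, PhMe, rt; then 15, DMAP (0.2 equiv), 0 °C → rt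
Reagents that add atoms: none
Why: Yamaguchi esterification, the standard way to make angelates without Z-to-E isomerisation, acylates the less hindered allylic C9 hydroxyl (flanked by the planar isopropenyl group) in preference to the C8 hydroxyl next to the branched ring carbon, and no stereocentre is touched.

Step 8
Reactants: 18 (1R,2R)-1-hydroxy-3-methyl-1-[(2R,3R)-4-methylidene-2-[(1E)-2-methylhexa-1,5-dien-1-yl]-5-oxooxolan-3-yl]but-3-en-2-yl (2Z)-2-methylbut-2-enoate
Product: 19 (1R,2R)-1-(acetyloxy)-3-methyl-1-[(2R,3S)-4-methylidene-2-[(1E)-2-methylhexa-1,5-dien-1-yl]-5-oxooxolan-3-yl]but-3-en-2-yl (2Z)-2-methylbut-2-enoate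
Conditions: Ac2O, pyridine, DMAP (cat.), CH2Cl2, 0 °C → rt
Reagents that add atoms: acetic anhydride, CC(=O)OC(C)=O
Why: Standard DMAP-catalysed acetylation of the remaining secondary C8 alcohol, to which the lactone, the angelate and the alkenes are inert.

Step 9
Reactants: 19 (1R,2R)-1-(acetyloxy)-3-methyl-1-[(2R,3S)-4-methylidene-2-[(1E)-2-methylhexa-1,5-dien-1-yl]-5-oxooxolan-3-yl]but-3-en-2-yl (2Z)-2-methylbut-2-enoate
Product: 20 (6R,7S,8R,9R)-8-acetoxy-9-[(2Z)-2-methylbut-2-enoyloxy]-(1(10)Z,4E)-germacra-1(10),4,11(13)-trien-12,6-olide (CNP0200690.1)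
Conditions: second-generation Hoveyda–Grubbs catalyst (H2IMes)Cl2Ru(=CH-C6H4-2-O-i-Pr) (15 mol% in portions), 1,4-benzoquinone (30 mol%), PhMe (1 mM), 80 °C, Ar sparge
Reagents that add atoms: none
Why: Ring-closing metathesis between the C1 vinyl group (where the catalyst loads) and the isopropenyl group releases ethene and closes the ten-membered ring, in which the new trisubstituted alkene is expected to be Z as is usual for medium rings, while the electron-poor methylidene-lactone and angelate alkenes stay out.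

**Compound list**
1 | 5-hexen-2-one | CC(=O)CCC=C | starting material
2 | diethyl {2-[methoxy(methyl)amino]-2-oxoethyl}phosphonate | CCOP(=O)(OCC)CC(=O)N(C)OC | starting material
3 | (2E)-N-methoxy-N,3-dimethylhepta-2,6-dienamide | CON(C)C(=O)/C=C(\C)CCC=C | intermediate
4 | (2E)-3-methylhepta-2,6-dienal | O=C/C=C(\C)CCC=C | intermediate
5 | 2,2'-methylenebis(4,4,5,5-tetramethyl-1,3,2-dioxaborolane) | CC1(C)OB(CB2OC(C)(C)C(C)(C)O2)OC1(C)C | starting material
6 | 2-bromoacrylic acid | OC(=O)C(Br)=C | starting material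
7 | lithiated bis(pinacolboryl)methane | [Li]C(B1OC(C)(C)C(C)(C)O1)B1OC(C)(C)C(C)(C)O1 | intermediate (not isolated)
8 | 2-[(1E,3E)-4-methylocta-1,3,7-trien-1-yl]-4,4,5,5-tetramethyl-1,3,2-dioxaborolane | CC1(C)OB(/C=C/C=C(\C)CCC=C)OC1(C)C | intermediate (not isolated)
9 | (3E,5E)-6-methyl-2-methylidenedeca-3,5,9-trienoic acid | C=C(C(=O)O)/C=C/C=C(\C)CCC=C | intermediate
10 | (5R)-3-(bromomethyl)-5-[(1E)-2-methylhexa-1,5-dien-1-yl]furan-2(5H)-one | O=C1O[C@H](/C=C(\C)CCC=C)C=C1CBr | intermediate
11 | 3-methylbut-2-enal | CC(C)=CC=O | starting material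
12 | bromo{[(5R)-5-[(1E)-2-methylhexa-1,5-dien-1-yl]-2-oxo-2,5-dihydrofuran-3-yl]methyl}zinc | Br[Zn]CC1=C[C@@H](/C=C(\C)CCC=C)OC1=O | intermediate (not isolated)
13 | (4R,5R)-4-[(1S)-1-hydroxy-3-methylbut-2-en-1-yl]-3-methylidene-5-[(1E)-2-methylhexa-1,5-dien-1-yl]oxolan-2-one | C=C1C(=O)O[C@H](/C=C(\C)CCC=C)[C@H]1[C@@H](O)C=C(C)C | intermediate
14 | (4R,5R)-4-[(1R,2R)-2-hydroperoxy-1-hydroxy-3-methylbut-3-en-1-yl]-3-methylidene-5-[(1E)-2-methylhexa-1,5-dien-1-yl]oxolan-2-one | C=C1C(=O)O[C@H](/C=C(\C)CCC=C)[C@H]1[C@@H](O)[C@H](OO)C(C)=C | intermediate (not isolated)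
15 | (4R,5R)-4-[(1R,2R)-1,2-dihydroxy-3-methylbut-3-en-1-yl]-3-methylidene-5-[(1E)-2-methylhexa-1,5-dien-1-yl]oxolan-2-one | C=C1C(=O)O[C@H](/C=C(\C)CCC=C)[C@H]1[C@@H](O)[C@H](O)C(C)=C | intermediate
16 | (2Z)-2-methylbut-2-enoic acid (angelic acid) | OC(=O)/C(C)=C\C | starting material
17 | (2Z)-2-methylbut-2-enoic 2,4,6-trichlorobenzoic anhydride | O=C(OC(=O)/C(C)=C\C)c1c(Cl)cc(Cl)cc1Cl | intermediate (not isolated)
18 | (1R,2R)-1-hydroxy-3-methyl-1-[(2R,3R)-4-methylidene-2-[(1E)-2-methylhexa-1,5-dien-1-yl]-5-oxooxolan-3-yl]but-3-en-2-yl (2Z)-2-methylbut-2-enoate | C=C1C(=O)O[C@H](/C=C(\C)CCC=C)[C@H]1[C@@H](O)[C@H](OC(=O)/C(C)=C\C)C(C)=C | intermediate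
19 | (1R,2R)-1-(acetyloxy)-3-methyl-1-[(2R,3S)-4-methylidene-2-[(1E)-2-methylhexa-1,5-dien-1-yl]-5-oxooxolan-3-yl]but-3-en-2-yl (2Z)-2-methylbut-2-enoate | C=C1C(=O)O[C@H](/C=C(\C)CCC=C)[C@H]1[C@@H](OC(C)=O)[C@H](OC(=O)/C(C)=C\C)C(C)=C | intermediate
20 | (6R,7S,8R,9R)-8-acetoxy-9-[(2Z)-2-methylbut-2-enoyloxy]-(1(10)Z,4E)-germacra-1(10),4,11(13)-trien-12,6-olide | C=C1C(=O)O[C@@H]2/C=C(\C)CC/C=C(/C)[C@@H](OC(=O)/C(C)=C\C)[C@H](OC(C)=O)[C@@H]12 | target

**Step count and risks**

Total steps: 9. Longest linear sequence: 9 steps (1 → 20); all other inputs are purchased.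

Three steps most likely to fail:

- **Step 4 (the new bromolactonisation).** The site of bromine transfer (C13 versus the C6=C7 or C4=C5 alkenes) and the ee are untested. A 1,2-adduct carrying bromine at C7 would give the same allylzinc in step 5, so the ee is the critical unknown. The fallback uses known chemistry, sets out from 4 and comes back at 10, replacing steps 3 and 4. Zinc–ProPhenol alkynylation of 4 with tert-butyldimethyl(prop-2-yn-1-yloxy)silane (Me2Zn, the ligand enantiomer that gives the R carbinol, Ph3P=O, PhMe) gives (4R,5E)-1-[(tert-butyldimethylsilyl)oxy]-6-methyldeca-5,9-dien-2-yn-4-ol F1. Hydroxyl-directed trans-hydroalumination with NaAlH2(OCH2CH2OCH3)2 and an iodine quench gives (2Z,4R,5E)-1-[(tert-butyldimethylsilyl)oxy]-2-iodo-6-methyldeca-2,5,9-trien-4-ol F2. Carbonylative lactonisation (PdCl2(PPh3)2 cat., CO 1 atm, K2CO3, THF) gives (5R)-3-{[(tert-butyldimethylsilyl)oxy]methyl}-5-[(1E)-2-methylhexa-1,5-dien-1-yl]furan-2(5H)-one F3. Ph3PBr2 in CH2Cl2 then turns the silyl ether directly into bromide 10.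

- **Step 6 (singlet-oxygen ene reaction).** The C4=C5 alkene may compete, and the threo preference may erode in this more crowded substrate. The fallback sets out from 13 and comes back at 15. Hydroxyl-directed epoxidation (VO(acac)2 cat., t-BuOOH, CH2Cl2, 0 °C) touches only the allylic-alcohol alkene and, under 1,3-allylic strain control, gives mainly the threo epoxy alcohol (4R,5R)-4-{(R)-[(2S)-3,3-dimethyloxiran-2-yl](hydroxy)methyl}-3-methylidene-5-[(1E)-2-methylhexa-1,5-dien-1-yl]oxolan-2-one F4. Base-induced epoxide-to-allylic-alcohol isomerisation with Et2Al(TMP) in PhMe at 0 °C (proton loss from a C10 methyl, C9–O bond untouched) then gives diol 15.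

- **Step 9 (ring-closing metathesis).** Closing a ten-membered ring onto a 1,1-disubstituted alkene flanked by an allylic ester may be slow, may give dimers or may give the E isomer. The fallback sets out from 15 and comes back at 20, closing the ring before acylation, where the free allylic hydroxyl speeds metathesis at the adjacent alkene and the substrate is less hindered. Metathesis of 15 with the same ruthenium catalyst gives (6R,7R,8R,9R)-8,9-dihydroxy-(1(10)Z,4E)-germacra-1(10),4,11(13)-trien-12,6-olide F5. Yamaguchi angeloylation with 17 at the allylic C9 hydroxyl gives (6R,7R,8R,9R)-8-hydroxy-9-[(2Z)-2-methylbut-2-enoyloxy]-(1(10)Z,4E)-germacra-1(10),4,11(13)-trien-12,6-olide F6. Acetylation (Ac2O, pyridine, DMAP) then gives 20.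

**Further compounds**
F1 | step 4 | (4R,5E)-1-[(tert-butyldimethylsilyl)oxy]-6-methyldeca-5,9-dien-2-yn-4-ol | O[C@H](/C=C(\C)CCC=C)C#CCO[Si](C)(C)C(C)(C)C
F2 | step 4 | (2Z,4R,5E)-1-[(tert-butyldimethylsilyl)oxy]-2-iodo-6-methyldeca-2,5,9-trien-4-ol | O[C@H](/C=C(\C)CCC=C)/C=C(\I)CO[Si](C)(C)C(C)(C)C
F3 | step 4 | (5R)-3-{[(tert-butyldimethylsilyl)oxy]methyl}-5-[(1E)-2-methylhexa-1,5-dien-1-yl]furan-2(5H)-one | O=C1O[C@H](/C=C(\C)CCC=C)C=C1CO[Si](C)(C)C(C)(C)C
F4 | step 6 | (4R,5R)-4-{(R)-[(2S)-3,3-dimethyloxiran-2-yl](hydroxy)methyl}-3-methylidene-5-[(1E)-2-methylhexa-1,5-dien-1-yl]oxolan-2-one | C=C1C(=O)O[C@H](/C=C(\C)CCC=C)[C@H]1[C@@H](O)[C@@H]2OC2(C)C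
F5 | step 9 | (6R,7R,8R,9R)-8,9-dihydroxy-(1(10)Z,4E)-germacra-1(10),4,11(13)-trien-12,6-olide | C=C1C(=O)O[C@@H]2/C=C(\C)CC/C=C(/C)[C@@H](O)[C@H](O)[C@@H]12
F6 | step 9 | (6R,7R,8R,9R)-8-hydroxy-9-[(2Z)-2-methylbut-2-enoyloxy]-(1(10)Z,4E)-germacra-1(10),4,11(13)-trien-12,6-olide | C=C1C(=O)O[C@@H]2/C=C(\C)CC/C=C(/C)[C@@H](OC(=O)/C(C)=C\C)[C@H](O)[C@@H]12
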